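**Plan**

- Numbering: lactone O1, C2 (C=O), C3, C4, C5; C6 is the hydroxymethyl carbon and O4 the hydroxyl oxygen on C4.
- Retrosynthesis: with O6 protected, O1–C2 is cut and the acyl carbon C2 is returned to O4, giving a cis-3,4-disubstituted oxetan-2-one. That ring is cut at C3–C4 and C2–O4 into an alkoxymethylketene (C2, C3, C6) and an α-silyloxy aldehyde (C4, C5, methyl, chain). The aldehyde is cut between the first and second side-chain CH2 (epoxide opening) and at the propyl–alkyne bond.
- Enabling feature: C2–C3–C4–O4 is a β-hydroxy acid (aldol) array that can close to a four-membered lactone, and the tertiary O1 on C5, one atom beyond C4, can then take the acyl group to form the five-membered ring. C6 and C5 cis on the oxetanone become C6 and O4 trans on the oxolanone.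
- Forward: C14 chain (alkyne alkylation, trans reduction, bromide), Grignard opening of the epoxide, bis-silyl ether, aldehyde. The [2+2] with the ketene from the acid chloride closes the oxetanone; desilylation triggers the β- to γ-lactone acyl shift; PMB removal ends the route.
- Stereochemistry: C5 comes from (S)-2-methylglycidol (no bond to it is broken); C3 and C4 are set together by the quinidine-derived catalyst in the [2+2]; the E alkene comes from dissolving-metal reduction of the alkyne.

Key step: step 10

Assumption: the quinidine-derived catalyst is taken to give the (3S,4S) oxetanone, the sense expected for the quinidine series in ketene–aldehyde additions; if the sense proves opposite, the pseudoenantiomeric O-trimethylsilylquinine is used in step 10 and nothing else changes.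

**Step 1**
Reactants: 1 undec-10-yn-1-ol; 2 n-propyl bromide
Product: 4 tetradec-10-yn-1-ol, via dilithium alkoxide acetylide 3 (not isolated)
Conditions: n-BuLi (2.1 equiv), THF/DMPU, −78 → 0 °C; then 2, 0 °C → rt; H2O
Reagents that add atoms: none
Why: Acetylide alkylation: in the dianion the carbon nucleophile is far more reactive than the lithium alkoxide, so SN2 attack on the primary bromide should extend the chain at carbon only.

**Step 2**
Reactants: 4 tetradec-10-yn-1-ol
Product: 5 (E)-tetradec-10-en-1-ol
Conditions: Na, NH3(l)/THF, −33 °C; then NH4Cl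
Reagents that add atoms: none
Why: Dissolving-metal reduction of an isolated dialkyl alkyne passes through the trans-vinyl anion and should give the E alkene, the alcohol being masked as its inert alkoxide.

**Step 3**
Reactants: 5 (E)-tetradec-10-en-1-ol
Product: 6 (E)-14-bromotetradec-4-ene
Conditions: CBr4, PPh3, CH2Cl2, 0 °C
Reagents that add atoms: carbon tetrabromide, BrC(Br)(Br)Br
Why: The Appel reaction converts the primary alcohol to the bromide under neutral conditions that leave the position and geometry of the alkene alone.

**Step 4**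
Reactants: 6 (E)-14-bromotetradec-4-ene; 7 (S)-2-methylglycidol
Product: 9 (2R,13E)-2-methylheptadec-13-ene-1,2-diol, via (E)-tetradec-10-enylmagnesium bromide 8 (not isolated)
Conditions: 6, Mg, THF, rt → 45 °C; then 8 (2.5 equiv), CuI (10 mol%), 7, THF, −40 → −10 °C
Reagents that add atoms: none
Why: Copper-catalysed Grignard opening of the epoxide: one equivalent deprotonates the hydroxyl and the organocopper species attacks the unsubstituted CH2 in an SN2 manner, so the carbinol centre of 7 is carried over unchanged (the descriptor becomes R only through a change in priorities).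

**Step 5**
Reactants: 9 (2R,13E)-2-methylheptadec-13-ene-1,2-diol
Product: 10 (2R,13E)-2-methyl-1,2-bis(triethylsilyloxy)heptadec-13-ene
Conditions: TESOTf (2.5 equiv), 2,6-lutidine, CH2Cl2, −78 → 0 °C
Reagents that add atoms: triethylsilyl trifluoromethanesulfonate, CC[Si](CC)(CC)OS(=O)(=O)C(F)(F)F
Why: Silylation with the silyl triflate and a hindered pyridine base is strong enough to cap the tertiary as well as the primary hydroxyl.

**Step 6**
Reactants: 10 (2R,13E)-2-methyl-1,2-bis(triethylsilyloxy)heptadec-13-ene
Product: 11 (2R,13E)-2-methyl-2-(triethylsilyloxy)heptadec-13-enal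
Conditions: (COCl)2, DMSO, CH2Cl2, −78 → −30 °C; then Et3N, −78 °C → rt
Reagents that add atoms: none
Why: Swern oxidation applied directly to the silyl ether: the chlorosulfonium salt cleaves the less hindered primary Si–O bond and the resulting alkoxysulfonium ion collapses to the aldehyde, while the tertiary silyl ether should stay and the aldehyde, having no α-hydrogen, cannot epimerise.

**Step 7**
Reactants: 12 p-methoxybenzyl alcohol; 13 methyl acrylate
Product: 14 methyl 3-(4-methoxybenzyloxy)propanoate
Conditions: NaH (5 mol%), THF, 0 °C → rt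
Reagents that add atoms: none
Why: Alkoxide-catalysed oxa-Michael addition of the benzylic alcohol to the acrylate; any transesterified ester converges on the same acid in the next step.

**Step 8**
Reactants: 14 methyl 3-(4-methoxybenzyloxy)propanoate
Product: 15 3-(4-methoxybenzyloxy)propanoic acid
Conditions: LiOH·H2O, THF/H2O, 0 °C → rt; then 1 M HCl to pH 3
Reagents that add atoms: lithium hydroxide, [Li+].[OH-]
Why: Saponification of the methyl ester, under which the ether is stable and the cold carboxylate does not undergo retro-Michael loss of the alkoxide.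

**Step 9**
Reactants: 15 3-(4-methoxybenzyloxy)propanoic acid
Product: 16 3-(4-methoxybenzyloxy)propanoyl chloride
Conditions: (COCl)2 (1.2 equiv), DMF (cat.), CH2Cl2, 0 °C → rt; concentrated and used at once
Reagents that add atoms: oxalyl chloride, O=C(Cl)C(=O)Cl
Why: Acid chloride formation through the Vilsmeier chloroiminium salt gives only gaseous by-products, and the benzylic ether should survive the short contact with HCl at 0 °C.

**Step 10**
Reactants: 11 (2R,13E)-2-methyl-2-(triethylsilyloxy)heptadec-13-enal; 16 3-(4-methoxybenzyloxy)propanoyl chloride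
Product: 18 (3S,4S)-3-{[(4-methoxybenzyl)oxy]methyl}-4-[(2R,13E)-2-(triethylsilyloxy)heptadec-13-en-2-yl]oxetan-2-one, via (4-methoxybenzyloxy)methylketene 17 (not isolated)
Conditions: O-trimethylsilylquinidine (15 mol%), LiI (3 equiv), iPr2NEt (2.5 equiv), CH2Cl2/Et2O (10:1), −78 °C, slow addition of 16 (2 equiv)
Reagents that add atoms: none
Why: Proposed new method: iPr2NEt turns 16 into ketene 17, which the quinuclidine nitrogen of the catalyst traps as a (Z)-acylammonium enolate; this enolate joins C3 to C4 of the LiI-bound aldehyde 11 through a closed, lithium-bridged transition state, and the aldolate oxygen O4 then attacks the acylammonium carbon C2 and releases the alkaloid, a 4-exo-trig closure that completes a stepwise net [2+2]. The closest known reaction is the cinchona alkaloid/lithium salt-catalysed acyl halide–aldehyde cyclocondensation of α-branched aliphatic aldehydes with alkyl-substituted acid chlorides to cis-3,4-disubstituted oxetan-2-ones, extended here to a fully α-substituted α-silyloxy aldehyde and a β-alkoxy acid chloride. The extension is reasonable because the α-oxygen raises the electrophilicity of the hindered carbonyl group, LiI is the stronger activator used for branched aldehydes, and at −78 °C the enolate should add faster than it expels the poor 4-methoxybenzyloxide leaving group by E1cB elimination. C3 and C4 are both set by the catalyst: the (Z)-enolate in the closed transition state gives the cis ring, and the quinidine framework shields one enolate face to give the (3S,4S) pair. The step needs enantiofacial control at the aldehyde and cis selectivity; the substrate should not oppose the catalyst, because the C5 centre of 11 differs only in methyl against a long alkyl chain and cannot epimerise.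

**Step 11**
Reactants: 18 (3S,4S)-3-{[(4-methoxybenzyl)oxy]methyl}-4-[(2R,13E)-2-(triethylsilyloxy)heptadec-13-en-2-yl]oxetan-2-one
Product: 20 (3S,4S,5R)-4-hydroxy-3-{[(4-methoxybenzyl)oxy]methyl}-5-methyl-5-[(11E)-pentadec-11-en-1-yl]oxolan-2-one, via hydroxy β-lactone 19 (not isolated)
Conditions: HF·pyridine, pyridine, THF, 0 °C → rt; then DBU (10 mol%), CH2Cl2, 0 °C
Reagents that add atoms: none
Why: Fluoride-mediated desilylation frees the C5 hydroxyl, which should attack the strained oxetanone carbonyl in a 5-exo-trig translactonisation (acyl shift from O4 to O1) driven by relief of ring strain; no bond to C3, C4 or C5 is broken, so the cis-oxetanone maps onto the 3,4-trans oxolanone.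

**Step 12**
Reactants: 20 (3S,4S,5R)-4-hydroxy-3-{[(4-methoxybenzyl)oxy]methyl}-5-methyl-5-[(11E)-pentadec-11-en-1-yl]oxolan-2-one
Product: 21 (3S,4S,5R)-4-hydroxy-3-(hydroxymethyl)-5-methyl-5-[(11E)-pentadec-11-en-1-yl]oxolan-2-one (CNP0165957.1)
Conditions: DDQ (1.5 equiv), CH2Cl2/pH 7 buffer (10:1), 0 °C → rt
Reagents that add atoms: none
Why: Oxidative cleavage of the 4-methoxybenzyl ether by DDQ in wet solvent should spare the isolated alkene, the lactone and the free hydroxyl, the buffered water intercepting the oxocarbenium ion before the C4 hydroxyl can close an anisylidene acetal.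

**Compound list**

1 | undec-10-yn-1-ol | C#CCCCCCCCCCO | starting material
2 | n-propyl bromide (1-bromopropane) | CCCBr | starting material
3 | dilithium alkoxide acetylide of 1 (formed in the flask) | [Li+].[Li+].[O-]CCCCCCCCCC#[C-] | intermediate
4 | tetradec-10-yn-1-ol | CCCC#CCCCCCCCCCO | intermediate
5 | (E)-tetradec-10-en-1-ol | CCC/C=C/CCCCCCCCCO | intermediate
6 | (E)-14-bromotetradec-4-ene | CCC/C=C/CCCCCCCCCBr | intermediate
7 | (S)-2-methylglycidol, [(2S)-2-methyloxiran-2-yl]methanol | C[C@]1(CO)CO1 | starting material
8 | (E)-tetradec-10-enylmagnesium bromide (formed in the flask) | CCC/C=C/CCCCCCCCC[Mg]Br | intermediate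
9 | (2R,13E)-2-methylheptadec-13-ene-1,2-diol | CCC/C=C/CCCCCCCCCC[C@@](C)(O)CO | intermediate
10 | (2R,13E)-2-methyl-1,2-bis(triethylsilyloxy)heptadec-13-ene | CCC/C=C/CCCCCCCCCC[C@@](C)(O[Si](CC)(CC)CC)CO[Si](CC)(CC)CC | intermediate
11 | (2R,13E)-2-methyl-2-(triethylsilyloxy)heptadec-13-enal | CCC/C=C/CCCCCCCCCC[C@@](C)(O[Si](CC)(CC)CC)C=O | intermediate
12 | p-methoxybenzyl alcohol (4-methoxybenzyl alcohol) | COc1ccc(CO)cc1 | starting material
13 | methyl acrylate | C=CC(=O)OC | starting material
14 | methyl 3-(4-methoxybenzyloxy)propanoate | COC(=O)CCOCc1ccc(OC)cc1 | intermediate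
15 | 3-(4-methoxybenzyloxy)propanoic acid | OC(=O)CCOCc1ccc(OC)cc1 | intermediate
16 | 3-(4-methoxybenzyloxy)propanoyl chloride | O=C(Cl)CCOCc1ccc(OC)cc1 | intermediate
17 | (4-methoxybenzyloxy)methylketene (formed in the flask) | O=C=CCOCc1ccc(OC)cc1 | intermediate
18 | (3S,4S)-3-{[(4-methoxybenzyl)oxy]methyl}-4-[(2R,13E)-2-(triethylsilyloxy)heptadec-13-en-2-yl]oxetan-2-one | O=C1O[C@H]([C@](C)(O[Si](CC)(CC)CC)CCCCCCCCCC/C=C/CCC)[C@@H]1COCc1ccc(OC)cc1 | intermediate
19 | (3S,4S)-4-[(2R,13E)-2-hydroxyheptadec-13-en-2-yl]-3-{[(4-methoxybenzyl)oxy]methyl}oxetan-2-one (formed in the flask) | O=C1O[C@H]([C@](C)(O)CCCCCCCCCC/C=C/CCC)[C@@H]1COCc1ccc(OC)cc1 | intermediate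
20 | (3S,4S,5R)-4-hydroxy-3-{[(4-methoxybenzyl)oxy]methyl}-5-methyl-5-[(11E)-pentadec-11-en-1-yl]oxolan-2-one | CCC/C=C/CCCCCCCCCC[C@@]1(C)OC(=O)[C@@H](COCc2ccc(OC)cc2)[C@@H]1O | intermediate
21 | (3S,4S,5R)-4-hydroxy-3-(hydroxymethyl)-5-methyl-5-[(11E)-pentadec-11-en-1-yl]oxolan-2-one | CCC/C=C/CCCCCCCCCC[C@@]1(C)OC(=O)[C@@H](CO)[C@@H]1O | target

**Count**

Total steps: 12. Longest linear sequence: 9 steps (steps 1–6, 10, 11, 12) from undec-10-yn-1-ol.

**Steps most likely to fail**

1. Step 10 (proposed new method). The hindered, fully α-substituted aldehyde may add to the ammonium enolate too slowly. Ketene dimerisation or E1cB loss of the benzylic alkoxide from the enolate could then take over, or facial selectivity could be poor. The fallback is an auxiliary-controlled syn-aldol reaction, setting out from 16 and 11 and returning at 20. Acid chloride 16 acylates lithiated (S)-4-benzyloxazolidin-2-one (n-BuLi, THF, −78 °C) to give the imide (4S)-4-benzyl-3-[3-(4-methoxybenzyloxy)propanoyl]oxazolidin-2-one F1. Its (Z)-boron enolate (Bu2BOTf, iPr2NEt, CH2Cl2, −78 → 0 °C) should add to 11 in an Evans syn-aldol reaction to give (4S)-4-benzyl-3-[(2S,3S,4R,15E)-3-hydroxy-2-{[(4-methoxybenzyl)oxy]methyl}-4-methyl-4-(triethylsilyloxy)nonadec-15-enoyl]oxazolidin-2-one F2, which carries the same C3/C4 arrangement as 18. HF·pyridine then removes the silyl group to give the diol imide (4S)-4-benzyl-3-[(2S,3S,4R,15E)-3,4-dihydroxy-2-{[(4-methoxybenzyl)oxy]methyl}-4-methylnonadec-15-enoyl]oxazolidin-2-one F3. Its tertiary hydroxyl displaces the oxazolidinone (catalytic DBU if required) and closes the γ-lactone 20.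

2. Step 11. The freed tertiary hydroxyl may be slow to take the acyl group, so that base opens the oxetanone by other paths or erodes C3 before the shift. The fallback separates ring opening from ring closure, setting out from 18 and returning at 20. Hydroxide (LiOH, THF/H2O, 0 °C) cleaves the acyl–oxygen bond of 18 to give (2S,3S,4R,15E)-3-hydroxy-2-{[(4-methoxybenzyl)oxy]methyl}-4-methyl-4-(triethylsilyloxy)nonadec-15-enoic acid F4. HF·pyridine removes the silyl group to give (2S,3S,4R,15E)-3,4-dihydroxy-2-{[(4-methoxybenzyl)oxy]methyl}-4-methylnonadec-15-enoic acid F5. This γ-hydroxy acid should lactonise under the acidic conditions (or with catalytic PPTS in toluene) to 20.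

3. Step 6. The primary silyl ether sits next to a quaternary carbon and may be cleaved too slowly under the oxidation conditions, or the two silyl ethers may be poorly differentiated. The fallback removes and oxidises in two separate operations, setting out from 10 and returning at 11. Mild acid methanolysis (PPTS, MeOH/CH2Cl2, 0 °C) should cleave only the primary silyl ether to give (2R,13E)-2-methyl-2-(triethylsilyloxy)heptadec-13-en-1-ol F6, which Dess–Martin periodinane (NaHCO3, CH2Cl2) oxidises to 11.

**Further compounds**

F1 | step 10 | (4S)-4-benzyl-3-[3-(4-methoxybenzyloxy)propanoyl]oxazolidin-2-one | O=C(CCOCc1ccc(OC)cc1)N1[C@@H](Cc2ccccc2)COC1=O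
F2 | step 10 | (4S)-4-benzyl-3-[(2S,3S,4R,15E)-3-hydroxy-2-{[(4-methoxybenzyl)oxy]methyl}-4-methyl-4-(triethylsilyloxy)nonadec-15-enoyl]oxazolidin-2-one | CCC/C=C/CCCCCCCCCC[C@@](C)(O[Si](CC)(CC)CC)[C@@H](O)[C@H](COCc1ccc(OC)cc1)C(=O)N1[C@@H](Cc2ccccc2)COC1=O
F3 | step 10 | (4S)-4-benzyl-3-[(2S,3S,4R,15E)-3,4-dihydroxy-2-{[(4-methoxybenzyl)oxy]methyl}-4-methylnonadec-15-enoyl]oxazolidin-2-one | CCC/C=C/CCCCCCCCCC[C@@](C)(O)[C@@H](O)[C@H](COCc1ccc(OC)cc1)C(=O)N1[C@@H](Cc2ccccc2)COC1=O
F4 | step 11 | (2S,3S,4R,15E)-3-hydroxy-2-{[(4-methoxybenzyl)oxy]methyl}-4-methyl-4-(triethylsilyloxy)nonadec-15-enoic acid | CCC/C=C/CCCCCCCCCC[C@@](C)(O[Si](CC)(CC)CC)[C@@H](O)[C@H](COCc1ccc(OC)cc1)C(=O)O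
F5 | step 11 | (2S,3S,4R,15E)-3,4-dihydroxy-2-{[(4-methoxybenzyl)oxy]methyl}-4-methylnonadec-15-enoic acid | CCC/C=C/CCCCCCCCCC[C@@](C)(O)[C@@H](O)[C@H](COCc1ccc(OC)cc1)C(=O)O
F6 | step 6 | (2R,13E)-2-methyl-2-(triethylsilyloxy)heptadec-13-en-1-ol | CCC/C=C/CCCCCCCCCC[C@@](C)(O[Si](CC)(CC)CC)CO
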